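The trans-2-aryl-3-(hydroxymethyl)-2,3-dihydrobenzofuran core is treated as a ring-contracted flavanone: the C3–C3a bond of the dihydrofuran ring and the exocyclic CH2OH carbon on C3 correspond to C3 and C4 of a 2-arylchroman-4-one. An enantioenriched (2R)-flavanone carrying an 8-benzyloxy group, a 6-bromide and a mesylated guaiacyl ring at C2 is therefore oxidised with iodine(III) in acidic trimethyl orthoformate. That one operation moves the fused arene carbon C4a from C4 to C3, contracts the pyranone to the dihydrofuran, sets the trans C3 stereocentre and leaves C4 as a methyl ester. The bromide is later turned into the aldehyde from which the flavonol is grown.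

Key step: step 7

Assumption: the (S)-configured tert-butyl pyridine-oxazoline ligand is taken to deliver the 2R flavanone, by analogy with its facial preference in additions to cyclic enones; should the sense prove opposite, its enantiomer is used and nothing else changes.

Step 1
Reactants: 1 2',3'-dihydroxyacetophenone
Product: 2 1-[3-(benzyloxy)-2-hydroxyphenyl]ethan-1-one
Conditions: NaH (2.1 equiv), THF–DMSO, 0 °C → rt; BnBr (1.0 equiv); aq. HCl quench
Reagents that add atoms: benzyl bromide, BrCc1ccccc1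
Why: Williamson etherification of the catecholate dianion, in which the 2-oxide is delocalised into and chelated by the acetyl group, so the single equivalent of benzyl bromide should react at the more nucleophilic 3-oxide.

Step 2
Reactants: 2 1-[3-(benzyloxy)-2-hydroxyphenyl]ethan-1-one
Product: 3 1-[3-(benzyloxy)-5-bromo-2-hydroxyphenyl]ethan-1-one
Conditions: NBS (1.05 equiv), MeCN, 0 °C → rt
Reagents that add atoms: N-bromosuccinimide, O=C1CCC(=O)N1Br
Why: Electrophilic aromatic bromination, directed by the free 2-OH to its only open para position C5, which is also meta to the acetyl group, whereas C4 and C6 are para and ortho to that deactivating group.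

Step 3
Reactants: 3 1-[3-(benzyloxy)-5-bromo-2-hydroxyphenyl]ethan-1-one
Product: 5 8-(benzyloxy)-6-bromo-4H-chromen-4-one, via enaminone 4 (not isolated)
Conditions: DMF dimethyl acetal (2.5 equiv), toluene, 100 °C; concentrate; conc. HCl, CH2Cl2, rt
Reagents that add atoms: N,N-dimethylformamide dimethyl acetal, COC(OC)N(C)C
Why: Enaminone–chromone annulation, in which the methyl ketone condenses with the formamide acetal and acid then promotes conjugate addition of the phenol and loss of dimethylamine (6-endo-trig addition–elimination) to close the pyranone.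

Step 4
Reactants: 6 2-methoxy-4-(4,4,5,5-tetramethyl-1,3,2-dioxaborolan-2-yl)phenol
Product: 7 2-methoxy-4-(4,4,5,5-tetramethyl-1,3,2-dioxaborolan-2-yl)phenyl methanesulfonate
Conditions: MsCl (1.2 equiv), Et3N (1.5 equiv), CH2Cl2, 0 °C
Reagents that add atoms: methanesulfonyl chloride, CS(=O)(=O)Cl
Why: O-Sulfonylation of the phenol under amine base leaves the pinacol boronate alone, and it is done first because a free guaiacol would not survive the periodate of the next step.

Step 5
Reactants: 7 2-methoxy-4-(4,4,5,5-tetramethyl-1,3,2-dioxaborolan-2-yl)phenyl methanesulfonate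
Product: 8 [3-methoxy-4-(methylsulfonyloxy)phenyl]boronic acid
Conditions: NaIO4 (3 equiv), NH4OAc (3 equiv), acetone–H2O 1:1, rt
Reagents that add atoms: water, O
Why: Oxidative deprotection of a pinacol boronate, in which periodate cleaves the diol out of the hydrolysis equilibrium and so releases the free boronic acid needed for transmetalation to palladium(II), under near-neutral conditions that the aryl mesylate tolerates.

Step 6
Reactants: 5 8-(benzyloxy)-6-bromo-4H-chromen-4-one; 8 [3-methoxy-4-(methylsulfonyloxy)phenyl]boronic acid (2 equiv)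
Product: 9 (2R)-8-(benzyloxy)-6-bromo-2-[3-methoxy-4-(methylsulfonyloxy)phenyl]chroman-4-one
Conditions: Pd(OCOCF3)2 (5 mol%), (S)-t-BuPyOx (6 mol%), NH4PF6 (30 mol%), H2O (5 equiv), ClCH2CH2Cl, 60 °C
Reagents that add atoms: none
Why: Enantioselective palladium(II)-catalysed conjugate addition of an arylboronic acid to a chromone, in which the aryl group passes from boron to the cationic Pd(II)–pyridine-oxazoline complex, face-selective carbopalladation of C2=C3 in the chiral pocket sets C2 as R, and protonolysis of the palladium enolate releases the flavanone; the aryl bromide and mesylate stay intact because no Pd(0) is involved.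

Step 7
Reactants: 9 (2R)-8-(benzyloxy)-6-bromo-2-[3-methoxy-4-(methylsulfonyloxy)phenyl]chroman-4-one
Product: 11 methyl (2R,3R)-7-(benzyloxy)-5-bromo-2-[3-methoxy-4-(methylsulfonyloxy)phenyl]-2,3-dihydro-1-benzofuran-3-carboxylate (trans), via enol ether 10 (not isolated)
Conditions: PhI(OAc)2 (1.3 equiv), conc. H2SO4 (1.5 equiv), HC(OMe)3, 0 °C → rt
Reagents that add atoms: trimethyl orthoformate, COC(OC)OC
Why: In the acidic orthoformate, flavanone 9 is ketalised and loses methanol to give enol ether 10; acid-activated PhI(OAc)2 then adds to C3 of 10 with methanol capture at C4, and reductive departure of iodobenzene from C3 is assisted by the fused arene carbon C4a, which shifts from C4 to C3 while the resulting C4 dimethoxycarbenium ion loses a methyl group to leave the ester. The closest known reaction type is the iodine(III)- or thallium(III)-mediated oxidative 1,2-aryl shift of aryl ketones, established for flavanones as a contraction to trans methyl 2-aryl-2,3-dihydrobenzofuran-3-carboxylates. The dihydrofuran ring arises by ring contraction and not by a cyclisation: ipso attack of C4a on C3 gives a bridged phenonium ion (formally 3-exo-tet), which opens by cleavage of C4–C4a so that the six-membered pyranone becomes the five-membered ring with C4 exocyclic. The new C3 stereocentre is controlled by C2: the iodane should add trans to the pseudo-equatorial C2 aryl group, and migration from the antiperiplanar C4–C4a bond with inversion at C3 then places the ester trans to that aryl group (2R,3R), which is also the more stable epimer. The step needs migration of C4a in preference to a shift of the C2 aryl group (isoflavone) or loss of a proton (flavone); C4a is electron-rich because it sits ortho to O1, while the mesyloxy group makes the C2 aryl ring a poor migrating group and disfavours ionisation of the C2–O bond, so the C2 configuration should be retained.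

Step 8
Reactants: 11 methyl (2R,3R)-7-(benzyloxy)-5-bromo-2-[3-methoxy-4-(methylsulfonyloxy)phenyl]-2,3-dihydro-1-benzofuran-3-carboxylate
Product: 12 4-[(2R,3S)-7-(benzyloxy)-5-bromo-3-(hydroxymethyl)-2,3-dihydro-1-benzofuran-2-yl]-2-methoxyphenyl methanesulfonate
Conditions: DIBAL-H (3 equiv), CH2Cl2, −78 → 0 °C; aq. Rochelle salt
Reagents that add atoms: none
Why: Ester reduction by a Lewis-acidic aluminium hydride at low temperature gives the primary alcohol without base, so C3–H is not enolised and the aryl bromide, benzyl ether and aryl mesylate are untouched; the C3 descriptor changes from R to S only because CH2OH ranks below C2.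

Step 9
Reactants: 12 4-[(2R,3S)-7-(benzyloxy)-5-bromo-3-(hydroxymethyl)-2,3-dihydro-1-benzofuran-2-yl]-2-methoxyphenyl methanesulfonate
Product: 13 4-[(2R,3S)-7-(benzyloxy)-5-ethenyl-3-(hydroxymethyl)-2,3-dihydro-1-benzofuran-2-yl]-2-methoxyphenyl methanesulfonate
Conditions: vinylboronic acid pinacol ester (1.5 equiv), Pd(dppf)Cl2 (5 mol%), K2CO3 (3 equiv), 1,4-dioxane–H2O 9:1, 80 °C
Reagents that add atoms: vinylboronic acid pinacol ester, C=CB1OC(C)(C)C(C)(C)O1
Why: Suzuki–Miyaura coupling in which Pd(0) inserts into the C–Br bond only, since aryl mesylates do not undergo oxidative addition to dppf-ligated palladium, and the free primary alcohol is tolerated.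

Step 10
Reactants: 13 4-[(2R,3S)-7-(benzyloxy)-5-ethenyl-3-(hydroxymethyl)-2,3-dihydro-1-benzofuran-2-yl]-2-methoxyphenyl methanesulfonate
Product: 14 4-[(2R,3S)-7-(benzyloxy)-5-formyl-3-(hydroxymethyl)-2,3-dihydro-1-benzofuran-2-yl]-2-methoxyphenyl methanesulfonate
Conditions: OsO4 (2 mol%), NaIO4 (4 equiv), 2,6-lutidine (2 equiv), 1,4-dioxane–H2O 3:1, rt
Reagents that add atoms: sodium periodate, [Na+].[O-]I(=O)(=O)=O (terminal oxidant, source of the aldehyde oxygen through the osmium cycle); osmium tetroxide, O=[Os](=O)(=O)=O (catalytic oxygen carrier)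
Why: Lemieux–Johnson oxidation, in which catalytic osmylation of the terminal styrene and periodate cleavage of the diol give the aryl aldehyde; the lutidine buffer limits over-oxidation, and 13 holds no other alkene and no free phenol.

Step 11
Reactants: 15 2,4,6-trihydroxyacetophenone
Product: 16 1-[2,4-bis(benzyloxy)-6-hydroxyphenyl]ethan-1-one
Conditions: BnBr (2.05 equiv), K2CO3 (2.2 equiv), DMF, rt
Reagents that add atoms: benzyl bromide, BrCc1ccccc1
Why: Williamson etherification under carbonate base alkylates two phenols, and the hydroxyl that remains is hydrogen-bonded to the acetyl group and resists further alkylation.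

Step 12
Reactants: 14 4-[(2R,3S)-7-(benzyloxy)-5-formyl-3-(hydroxymethyl)-2,3-dihydro-1-benzofuran-2-yl]-2-methoxyphenyl methanesulfonate; 16 1-[2,4-bis(benzyloxy)-6-hydroxyphenyl]ethan-1-one
Product: 18 (E)-1-[2,4-bis(benzyloxy)-6-hydroxyphenyl]-3-[(2R,3S)-7-(benzyloxy)-2-(4-hydroxy-3-methoxyphenyl)-3-(hydroxymethyl)-2,3-dihydro-1-benzofuran-5-yl]prop-2-en-1-one, via mesylated chalcone 17 (not isolated)
Conditions: KOH (50% aq., 15 equiv), EtOH–THF, rt; then 50 °C; 1 M HCl work-up
Reagents that add atoms: none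
Why: Claisen–Schmidt condensation (aldol addition and E1cB dehydration) of the acetophenone enolate with the non-enolisable aldehyde should give E-chalcone 17, and continued exposure to warm hydroxide hydrolyses the aryl methanesulfonate at sulfur, so the guaiacyl phenol is released at a stage where every other phenol is benzylated or present as a phenoxide.

Step 13
Reactants: 18 (E)-1-[2,4-bis(benzyloxy)-6-hydroxyphenyl]-3-[(2R,3S)-7-(benzyloxy)-2-(4-hydroxy-3-methoxyphenyl)-3-(hydroxymethyl)-2,3-dihydro-1-benzofuran-5-yl]prop-2-en-1-one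
Product: 20 5,7-bis(benzyloxy)-2-[(2R,3S)-7-(benzyloxy)-2-(4-hydroxy-3-methoxyphenyl)-3-(hydroxymethyl)-2,3-dihydro-1-benzofuran-5-yl]-3-hydroxy-4H-chromen-4-one, via dihydroflavonol 19 (not isolated)
Conditions: 30% H2O2 (6 equiv), 2 M NaOH, MeOH–THF, 0 °C → rt; 1 M HCl work-up
Reagents that add atoms: hydrogen peroxide, OO
Why: Algar–Flynn–Oyamada reaction, in which alkaline hydrogen peroxide oxygenates the enone, the 2'-phenoxide closes the pyranone at the β-carbon to give 3-hydroxyflavanone 19, and this is dehydrogenated in the same medium to the flavonol; the two stereocentres of the dihydrobenzofuran are remote and should not be affected.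

Step 14
Reactants: 20 5,7-bis(benzyloxy)-2-[(2R,3S)-7-(benzyloxy)-2-(4-hydroxy-3-methoxyphenyl)-3-(hydroxymethyl)-2,3-dihydro-1-benzofuran-5-yl]-3-hydroxy-4H-chromen-4-one
Product: 21 2,3-dehydrosilychristin, 3,5,7-trihydroxy-2-[(2R,3S)-7-hydroxy-2-(4-hydroxy-3-methoxyphenyl)-3-(hydroxymethyl)-2,3-dihydro-1-benzofuran-5-yl]-4H-chromen-4-one
Conditions: H2 (1 atm), 10% Pd/C, THF–MeOH, rt
Reagents that add atoms: none
Why: Catalytic hydrogenolysis removes the three aryl benzyl ethers, which should cleave faster than the cyclic benzylic C2–O bond of the dihydrobenzofuran, while the flavonol C2=C3 bond (part of a vinylogous ester) is not hydrogenated under these conditions, so no stereocentre is touched.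

Compound list
1 | 2',3'-dihydroxyacetophenone | CC(=O)c1cccc(O)c1O | starting material
2 | 1-[3-(benzyloxy)-2-hydroxyphenyl]ethan-1-one | CC(=O)c1cccc(OCc2ccccc2)c1O | intermediate
3 | 1-[3-(benzyloxy)-5-bromo-2-hydroxyphenyl]ethan-1-one | CC(=O)c1cc(Br)cc(OCc2ccccc2)c1O | intermediate
4 | (E)-1-[3-(benzyloxy)-5-bromo-2-hydroxyphenyl]-3-(dimethylamino)prop-2-en-1-one | CN(C)/C=C/C(=O)c1cc(Br)cc(OCc2ccccc2)c1O | intermediate
5 | 8-(benzyloxy)-6-bromo-4H-chromen-4-one | O=c1ccoc2c(OCc3ccccc3)cc(Br)cc12 | intermediate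
6 | 2-methoxy-4-(4,4,5,5-tetramethyl-1,3,2-dioxaborolan-2-yl)phenol | COc1cc(B2OC(C)(C)C(C)(C)O2)ccc1O | starting material
7 | 2-methoxy-4-(4,4,5,5-tetramethyl-1,3,2-dioxaborolan-2-yl)phenyl methanesulfonate | COc1cc(B2OC(C)(C)C(C)(C)O2)ccc1OS(C)(=O)=O | intermediate
8 | [3-methoxy-4-(methylsulfonyloxy)phenyl]boronic acid | COc1cc(B(O)O)ccc1OS(C)(=O)=O | intermediate
9 | (2R)-8-(benzyloxy)-6-bromo-2-[3-methoxy-4-(methylsulfonyloxy)phenyl]chroman-4-one | COc1cc([C@@H]2Oc3c(OCc4ccccc4)cc(Br)cc3C(=O)C2)ccc1OS(C)(=O)=O | intermediate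
10 | (2R)-8-(benzyloxy)-6-bromo-4-methoxy-2-[3-methoxy-4-(methylsulfonyloxy)phenyl]-2H-chromene | COc1cc([C@@H]2Oc3c(OCc4ccccc4)cc(Br)cc3C(OC)=C2)ccc1OS(C)(=O)=O | intermediate
11 | methyl (2R,3R)-7-(benzyloxy)-5-bromo-2-[3-methoxy-4-(methylsulfonyloxy)phenyl]-2,3-dihydro-1-benzofuran-3-carboxylate (trans) | COc1cc([C@@H]2Oc3c(OCc4ccccc4)cc(Br)cc3[C@H]2C(=O)OC)ccc1OS(C)(=O)=O | intermediate
12 | 4-[(2R,3S)-7-(benzyloxy)-5-bromo-3-(hydroxymethyl)-2,3-dihydro-1-benzofuran-2-yl]-2-methoxyphenyl methanesulfonate | COc1cc([C@@H]2Oc3c(OCc4ccccc4)cc(Br)cc3[C@H]2CO)ccc1OS(C)(=O)=O | intermediate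
13 | 4-[(2R,3S)-7-(benzyloxy)-5-ethenyl-3-(hydroxymethyl)-2,3-dihydro-1-benzofuran-2-yl]-2-methoxyphenyl methanesulfonate | COc1cc([C@@H]2Oc3c(OCc4ccccc4)cc(C=C)cc3[C@H]2CO)ccc1OS(C)(=O)=O | intermediate
14 | 4-[(2R,3S)-7-(benzyloxy)-5-formyl-3-(hydroxymethyl)-2,3-dihydro-1-benzofuran-2-yl]-2-methoxyphenyl methanesulfonate | COc1cc([C@@H]2Oc3c(OCc4ccccc4)cc(C=O)cc3[C@H]2CO)ccc1OS(C)(=O)=O | intermediate
15 | 2,4,6-trihydroxyacetophenone | CC(=O)c1c(O)cc(O)cc1O | starting material
16 | 1-[2,4-bis(benzyloxy)-6-hydroxyphenyl]ethan-1-one | CC(=O)c1c(O)cc(OCc2ccccc2)cc1OCc1ccccc1 | intermediate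
17 | 4-[(2R,3S)-7-(benzyloxy)-5-{(E)-3-[2,4-bis(benzyloxy)-6-hydroxyphenyl]-3-oxoprop-1-en-1-yl}-3-(hydroxymethyl)-2,3-dihydro-1-benzofuran-2-yl]-2-methoxyphenyl methanesulfonate | COc1cc([C@@H]2Oc3c(OCc4ccccc4)cc(/C=C/C(=O)c4c(O)cc(OCc5ccccc5)cc4OCc4ccccc4)cc3[C@H]2CO)ccc1OS(C)(=O)=O | intermediate
18 | (E)-1-[2,4-bis(benzyloxy)-6-hydroxyphenyl]-3-[(2R,3S)-7-(benzyloxy)-2-(4-hydroxy-3-methoxyphenyl)-3-(hydroxymethyl)-2,3-dihydro-1-benzofuran-5-yl]prop-2-en-1-one | COc1cc([C@@H]2Oc3c(OCc4ccccc4)cc(/C=C/C(=O)c4c(O)cc(OCc5ccccc5)cc4OCc4ccccc4)cc3[C@H]2CO)ccc1O | intermediate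
19 | 5,7-bis(benzyloxy)-2-[(2R,3S)-7-(benzyloxy)-2-(4-hydroxy-3-methoxyphenyl)-3-(hydroxymethyl)-2,3-dihydro-1-benzofuran-5-yl]-3-hydroxychroman-4-one (trans at the chromanone, both diastereomers) | COc1cc([C@@H]2Oc3c(OCc4ccccc4)cc(C4Oc5cc(OCc6ccccc6)cc(OCc6ccccc6)c5C(=O)C4O)cc3[C@H]2CO)ccc1O | intermediate
20 | 5,7-bis(benzyloxy)-2-[(2R,3S)-7-(benzyloxy)-2-(4-hydroxy-3-methoxyphenyl)-3-(hydroxymethyl)-2,3-dihydro-1-benzofuran-5-yl]-3-hydroxy-4H-chromen-4-one | COc1cc([C@@H]2Oc3c(OCc4ccccc4)cc(-c4oc5cc(OCc6ccccc6)cc(OCc6ccccc6)c5c(=O)c4O)cc3[C@H]2CO)ccc1O | intermediate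
21 | 2,3-dehydrosilychristin, 3,5,7-trihydroxy-2-[(2R,3S)-7-hydroxy-2-(4-hydroxy-3-methoxyphenyl)-3-(hydroxymethyl)-2,3-dihydro-1-benzofuran-5-yl]-4H-chromen-4-one | COc1cc([C@@H]2Oc3c(O)cc(-c4oc5cc(O)cc(O)c5c(=O)c4O)cc3[C@H]2CO)ccc1O | target

Total step count: 14. Longest linear sequence: 11 steps (steps 1, 2, 3, 6, 7, 8, 9, 10, 12, 13, 14, from 1 to 21).

Steps most likely to fail

Step 7. At the C3-iodanyl ketal, loss of a proton (dehydrogenation towards the flavone) or a shift of the C2 aryl group can compete with migration of C4a, and prolonged acid may open the pyranone and erode the C2 configuration. The fallback sets out from 9 and comes back at 11; it is a Wolff ring contraction, in which only the carbon bound to the acyl group (C4a) can migrate. Flavanone 9 is condensed with tert-butoxybis(dimethylamino)methane (toluene, 60 °C) to give the 3-(dimethylaminomethylidene)flavanone F1. Deformylative diazo transfer with tosyl azide (CH2Cl2, rt) should then give the 3-diazo ketone F2, whose C2 is arranged in space as in 9 and only carries a different descriptor. Irradiation at 350 nm in methanol should give, by Wolff rearrangement and methanol capture of the ketene, ester 11 together with its cis epimer F3. A catalytic amount of DBU in CH2Cl2 should equilibrate F3 to trans 11 by enolisation at C3.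

Step 13. With a 6'-alkoxy chalcone the phenoxide can close on the α-carbon (5-exo) and lead towards an aurone, and alkaline peroxide can also cleave the enone. The fallback sets out from 14 and 16 and comes back at 20; it separates epoxidation, ring closure and dehydrogenation. Acetophenone 16 is protected with NaH and MOMCl (THF, 0 °C) as the MOM ether F4. Condensation of F4 with 14 under the conditions of step 12 should give first the mesylated MOM chalcone F5 and, after hydrolysis of the sulfonate in the same flask, the phenolic MOM chalcone F6. Weitz–Scheffer epoxidation (H2O2, NaOH, MeOH–THF, 0 °C) should give the trans epoxy ketone F7 as two diastereomers. HCl in MeOH at 50 °C removes the MOM group, and the freed phenol opens the epoxide at the benzylic carbon (6-endo) to give dihydroflavonol 19, here isolated. Heating 19 in pyridine under air, the base-mediated aerobic dehydrogenation of a 3-hydroxyflavanone, should give flavonol 20.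

Step 6. Carbopalladation of the 8-alkoxychromone may be slow or poorly face-selective, and the boronic acid may protodeboronate before it transmetalates. The fallback sets out from 5 and 8 and comes back at 9; it replaces asymmetric catalysis by resolution. Conjugate addition with an achiral catalyst (Pd(OCOCF3)2, 2,2'-bipyridine, aqueous AcOH–THF, 60 °C) should give the racemic flavanone F8. Preparative chromatography on a chiral stationary phase then delivers 9, and the unwanted 2S enantiomer F9 can be racemised with catalytic DBU, through reversible opening to the chalcone, and recycled.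

Further compounds
F1 | step 7 | (2S)-8-(benzyloxy)-6-bromo-3-[(E)-(dimethylamino)methylidene]-2-[3-methoxy-4-(methylsulfonyloxy)phenyl]chroman-4-one | COc1cc([C@@H]2Oc3c(OCc4ccccc4)cc(Br)cc3C(=O)/C2=C/N(C)C)ccc1OS(C)(=O)=O
F2 | step 7 | (2S)-8-(benzyloxy)-6-bromo-3-diazo-2-[3-methoxy-4-(methylsulfonyloxy)phenyl]chroman-4-one | COc1cc([C@@H]2Oc3c(OCc4ccccc4)cc(Br)cc3C(=O)C2=[N+]=[N-])ccc1OS(C)(=O)=O
F3 | step 7 | methyl (2R,3S)-7-(benzyloxy)-5-bromo-2-[3-methoxy-4-(methylsulfonyloxy)phenyl]-2,3-dihydro-1-benzofuran-3-carboxylate (cis) | COc1cc([C@@H]2Oc3c(OCc4ccccc4)cc(Br)cc3[C@@H]2C(=O)OC)ccc1OS(C)(=O)=O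
F4 | step 13 | 1-[2,4-bis(benzyloxy)-6-(methoxymethoxy)phenyl]ethan-1-one | CC(=O)c1c(OCOC)cc(OCc2ccccc2)cc1OCc1ccccc1
F5 | step 13 | 4-[(2R,3S)-7-(benzyloxy)-5-{(E)-3-[2,4-bis(benzyloxy)-6-(methoxymethoxy)phenyl]-3-oxoprop-1-en-1-yl}-3-(hydroxymethyl)-2,3-dihydro-1-benzofuran-2-yl]-2-methoxyphenyl methanesulfonate | COc1cc([C@@H]2Oc3c(OCc4ccccc4)cc(/C=C/C(=O)c4c(OCOC)cc(OCc5ccccc5)cc4OCc4ccccc4)cc3[C@H]2CO)ccc1OS(C)(=O)=O
F6 | step 13 | (E)-1-[2,4-bis(benzyloxy)-6-(methoxymethoxy)phenyl]-3-[(2R,3S)-7-(benzyloxy)-2-(4-hydroxy-3-methoxyphenyl)-3-(hydroxymethyl)-2,3-dihydro-1-benzofuran-5-yl]prop-2-en-1-one | COc1cc([C@@H]2Oc3c(OCc4ccccc4)cc(/C=C/C(=O)c4c(OCOC)cc(OCc5ccccc5)cc4OCc4ccccc4)cc3[C@H]2CO)ccc1O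
F7 | step 13 | [2,4-bis(benzyloxy)-6-(methoxymethoxy)phenyl]{3-[(2R,3S)-7-(benzyloxy)-2-(4-hydroxy-3-methoxyphenyl)-3-(hydroxymethyl)-2,3-dihydro-1-benzofuran-5-yl]oxiran-2-yl}methanone (trans epoxide, both diastereomers) | COc1cc([C@@H]2Oc3c(OCc4ccccc4)cc(C4OC4C(=O)c4c(OCOC)cc(OCc5ccccc5)cc4OCc4ccccc4)cc3[C@H]2CO)ccc1O
F8 | step 6 | rac-8-(benzyloxy)-6-bromo-2-[3-methoxy-4-(methylsulfonyloxy)phenyl]chroman-4-one | COc1cc(C2Oc3c(OCc4ccccc4)cc(Br)cc3C(=O)C2)ccc1OS(C)(=O)=O
F9 | step 6 | (2S)-8-(benzyloxy)-6-bromo-2-[3-methoxy-4-(methylsulfonyloxy)phenyl]chroman-4-one | COc1cc([C@H]2Oc3c(OCc4ccccc4)cc(Br)cc3C(=O)C2)ccc1OS(C)(=O)=O
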